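A one-step world, starting material to target and stop, needs a single count, the forward constant at the flask's temperature times the run time. Our flask has more steps, so we first ask which constants must be known well.

| setting | grey | amber | violet |
|---|---|---|---|
| starting material | 0.87 M | 0.87 M | 0.87 M |
| protic impurity | 0.0870 M | 0.0870 M | 0.0870 M |
| temperature | −25 °C | 5 °C | 35 °C |
| time | 4.0 min | 4.0 min | 4.0 min |

* which flask leads in amount of target, in percent of the starting material charged ("all alike" within 1.5 percentage points) (grey / amber / violet / all alike)
* how much target is there at the end, in percent of the starting material charged: grey
* how much target is there at the end, in percent of the starting material charged: amber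
* how much target is there at the end, in percent of the starting material charged: violet

- percent here means starting material units held: one homo dimer counts as two
- for a step with 2 of a species take k times the square, and two of it per event
- constants are those at 35 °C; use the activation energies and enthalpies for any other temperature

    2 starting material → homo dimer (k1 = 0.0267 M⁻¹ s⁻¹, Ea1 = 74.0 kJ mol⁻¹)
    starting material ⇌ target (K2 = 1.49, k2 = 0.0661 s⁻¹, Ea2 = 70.0 kJ mol⁻¹, ΔH2 = −31.0 kJ mol⁻¹)
    starting material + protic impurity → quenched substrate (k3 = 0.0266 M⁻¹ s⁻¹, Ea3 = 64.0 kJ mol⁻¹)
    target ⇌ isomer of the product (K4 = 7.47, k4 = 0.00202 s⁻¹, Ea4 = 78.0 kJ mol⁻¹, ΔH4 = −38.0 kJ mol⁻¹)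
    target → over-reaction product (k5 = 0.0674 s⁻¹, Ea5 = 86.0 kJ mol⁻¹)
    (constants at 35 °C)

Starting material also pairs to homo dimer and meets protic impurity, while target returns to starting material, turns to isomer of the product and goes on to over-reaction product. We test each path on amber, with its constants carried down from the reference temperature.

1. In amber the isomer path runs at 0.00454 min⁻¹, slower than over-reaction at 0.108 min⁻¹, so an error in it moves little and we drop it.

2. In amber the impurity takes starting material at 0.00939 min⁻¹, slower than the forward step at 0.208 min⁻¹, so we drop it too.

3. In amber the equilibrium constant is 5.49, so the return step runs at 0.0379 min⁻¹, slower than over-reaction. We drop it and accept that this errs upward.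

4. The dimer path stays. At the charge in amber it uses starting material at 0.124 min⁻¹ against 0.208 min⁻¹ for the forward step, so an error in it changes the making share, 62.7%.

5. Two counts remain. The feed count is both paths from starting material times the run time, 1.33 in amber. The over-reaction constant at the flask's temperature times the run time is 0.433 in amber, and this is the drain count, the number of target lifetimes against over-reaction that the run holds.

6. With feed count F and drain count D, target is the making share times F/(D−F) times (exp(−F) − exp(−D)). We reckon 35.7% for amber. Grey's forward count gives 2.15%, and its drain count is 0.00483. Violet's drain count is 16.2, so we expect amber ahead of both.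

The forecast names amber, with 2.1% for grey, 34.5% for amber and 0.02% for violet, on the ground that at amber's temperature “over-reaction is slow enough”. Our amber figure stands above its figure.

The simulation gives amber in the lead, with 2.10% for grey, 34.8% for amber and 0.0217% for violet.

Violet's drain count of 16.2 stands far above amber's 0.433, and the run with over-reaction struck out shows what that costs. Violet's target then ends at 15.6% instead of 0.0217%, the largest single effect.

For violet's charges run at 10 °C, the feed count is 2.29 and the drain count 0.835, so the reckoning gives 32.5%. The simulation gives 32.1%.

All constants belong to no real substance; what happens was integrated by code.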